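The constants used here are those of an exercise; the result is computed.

Weigh the nucleophile closely.

common to all: electrophile 1.4 M; gas 200 mM (held); time 40 min

| flask | nucleophile |
|---|---|
| Saturday's | 1.30 M |
| Tuesday's | 2.00 M |
| Sunday's | 3.00 M |

    gas ⇌ free base, rate k1*(csat - [free base]) (k1 = 0.62 min⁻¹, csat = 200 mM)
    electrophile + nucleophile → acid set free + target (k2 = 0.021 L mol⁻¹ min⁻¹)
    nucleophile + acid set free ⇌ protonated nucleophile, settled at all times (K3 = 300 L mol⁻¹)
    target ⇌ isomer of the product (K4 = 2.8, k4 = 0.019 min⁻¹)
    acid set free + free base ⇌ salt of the base (K5 = 9.5 L mol⁻¹, k5 = 1.2 L mol⁻¹ min⁻¹)
    electrophile + target → side product (k6 = 0.030 L mol⁻¹ min⁻¹)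

- part of the electrophile that has reacted at the end, Saturday's
- part of the electrophile that has reacted at the end, Tuesday's
- part of the electrophile that has reacted at the end, Sunday's
- what raising the concentration of nucleophile from its lowest to its highest value here does to the part of the electrophile that has reacted (changes below 5 percentage points count as none) (it falls / it rises / no change)

- percentages count the electrophile that a species holds: one side product counts as two
- at the start none of free base is dissolved
- run time (Saturday's): 40 min

The gas loads the free base within about 1.61 min, far quicker than the run, so the free base is present early. But it bids poorly for the acid set free: the nucleophile's pull is 390 at Saturday's start, against 1.90 for the free base. So each coupling of electrophile with nucleophile costs two nucleophiles, one joined and one protonated.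

The electrophile has a second exit, since target attacks it. At any moment its pace of loss is the coupling constant times [nucleophile] plus the burn constant times [target]. The two terms are equal when [target] equals the ridge ratio times [nucleophile], where the ridge ratio is the coupling constant over the burn constant (a selectivity factor), 0.700.

This comparison drifts: [target] starts from zero, and [nucleophile] falls as coupling proceeds. We assume target has reached the ridge by the end, which makes the closing pace twice the coupling term. Coupling alone, at two nucleophiles each, leaves 0.228 M of nucleophile in Saturday's, 0.459 M in Tuesday's and 0.948 M in Sunday's. Averaging the opening and closing paces over the run, we expect 52.2%, 70.7% and 87.2%.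

The forecast gives 51.5%, 68% and 83%, and its verdict is it rises, on the ground: “Each turnover thus costs two nucleophiles”.

The simulation gives 51.8%, 69.2% and 84.6%; it rises, by 33 percentage points across the series, and our Sunday's figure stands 2.6 points high. Tuesday's answer moves by 5 points with the nucleophile at 1.77 M or 2.26 M. At the end of Saturday's, [target] is 0.186 M against a ridge mark of 0.193 M. At the end of Sunday's it stands lower than the mark we assumed, 0.416 M against 0.795 M.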